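## Retrosynthetic overview

1. The C6–O ester bond is made last: angelic acid opens the cis-5,6-epoxide of a 4-hydroxy epoxy-cyclodecane at C6 with inversion, which sets C6 and frees O5 without protecting groups.
2. The epoxide comes from hydroxyl-directed epoxidation of a (Z)-cyclodecenol. The ten-membered carbocycle (the only ring of the target) is closed before that by ring-closing metathesis of an acyclic diene diol.
3. In the diene, C7/C11 come from asymmetric epoxidation of a prenyl terminus followed by vinyl-copper opening; C4 comes from Sharpless epoxidation of methallyl alcohol; C10 comes from (R)-citronellyl bromide.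
4. Ring order: carbocycle (step 6), then the transient oxirane (step 7), which is opened in step 8.

Assumption: germacrane locants are used in the text (C6 = ester carbon, C5 = secondary carbinol, C4 = methyl carbinol, C7 = carbon bearing the C11 hydroxyisopropyl group, C10 = secondary methyl carbon); (R)-citronellyl bromide is taken as a bought material.

## Route

Step 1
Reactants: 1 2-methylprop-2-en-1-ol (methallyl alcohol)
Product: 3 [(2R)-2-methyloxiran-2-yl]methyl 4-methylbenzenesulfonate, via (S)-2-methylglycidol 2 (not isolated)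
Conditions: Ti(OiPr)4 (5 mol%), L-(+)-DIPT (6 mol%), cumene hydroperoxide, 4 Å MS, CH2Cl2, −20 °C; then P(OMe)3; TsCl, Et3N, DMAP (cat.), −10 °C
Reagents that add atoms: cumene hydroperoxide CC(C)(OO)c1ccccc1; 4-toluenesulfonyl chloride Cc1ccc(cc1)S(=O)(=O)Cl
Why: Sharpless asymmetric epoxidation of a 2-substituted allylic alcohol, in which the L-(+)-tartrate titanium catalyst delivers oxygen to one enantioface to give (S)-epoxy alcohol 2 (this C–O bond formation sets the future C4 carbinol), and in-situ tosylation avoids isolating the water-soluble glycidol.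

Step 2
Reactants: 4 (R)-citronellyl bromide [(6R)-8-bromo-2,6-dimethyloct-2-ene]; 3 [(2R)-2-methyloxiran-2-yl]methyl 4-methylbenzenesulfonate
Product: 6 (2R,6S)-2-hydroxy-2,6,10-trimethylundec-9-en-1-yl 4-methylbenzenesulfonate, via (R)-citronellylmagnesium bromide 5 (not isolated)
Conditions: 4, Mg, THF, 40 °C; then CuI (10 mol%), 3, THF, −40 → −20 °C
Reagents that add atoms: none
Why: Copper-catalysed Grignard opening of a terminal epoxide at its CH2 (the neopentyl tosylate is inert at low temperature), so the C4–O bond is untouched and the C10 methyl centre is carried unchanged from 4.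

Step 3
Reactants: 6 (2R,6S)-2-hydroxy-2,6,10-trimethylundec-9-en-1-yl 4-methylbenzenesulfonate
Product: 8 (3R,7S)-3,7,11-trimethyldodeca-1,10-dien-3-ol, via terminal epoxide 7 (not isolated)
Conditions: Me3S+ I− (4 equiv), n-BuLi (3.9 equiv), THF, −10 °C; then 6, −10 °C → rt
Reagents that add atoms: trimethylsulfonium iodide C[S+](C)C.[I-]
Why: The alkoxide closes onto the tosylate to give epoxide 7, which dimethylsulfonium methylide opens at CH2 before the betaine loses Me2S (one-carbon homologation of an epoxide to an allylic alcohol), and no bond to C4 is broken.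

Step 4
Reactants: 8 (3R,7S)-3,7,11-trimethyldodeca-1,10-dien-3-ol
Product: 9 (3R,7S)-9-[(2R)-3,3-dimethyloxiran-2-yl]-3,7-dimethylnon-1-en-3-ol
Conditions: D-fructose-derived Shi ketone (30 mol%), KHSO5 (as 2KHSO5·KHSO4·K2SO4), K2CO3, Bu4NHSO4, MeCN/DMM/aq. Na2B4O7 buffer, 0 °C
Reagents that add atoms: potassium peroxymonosulfate [K+].[O-]S(=O)(=O)OO
Why: Shi asymmetric epoxidation, in which the chiral dioxirane attacks only the electron-rich trisubstituted alkene (not the vinyl carbinol) through a spiro transition state and sets the (R) epoxide carbon (future C7) under catalyst control.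

Step 5
Reactants: 9 (3R,7S)-9-[(2R)-3,3-dimethyloxiran-2-yl]-3,7-dimethylnon-1-en-3-ol
Product: 10 (3R,6S,10R)-3-ethenyl-2,6,10-trimethyldodec-11-ene-2,10-diol
Conditions: CH2=CHMgBr (5 equiv), CuI (20 mol%), THF, −30 °C → rt
Reagents that add atoms: vinylmagnesium bromide C=C[Mg]Br
Why: Copper-mediated SN2 opening of the trisubstituted epoxide at its less substituted carbon with inversion puts the vinyl group on C7 in the (R) configuration and leaves the C11 tertiary alcohol.

Step 6
Reactants: 10 (3R,6S,10R)-3-ethenyl-2,6,10-trimethyldodec-11-ene-2,10-diol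
Product: 11 (1R,2Z,4R,7S)-4-(2-hydroxypropan-2-yl)-1,7-dimethylcyclodec-2-en-1-ol
Conditions: RuCl2(=CHPh)(H2IMes)(PCy3) (second-generation Grubbs catalyst, 10 mol%), toluene (1 mM), 80 °C
Reagents that add atoms: none
Why: Ring-closing metathesis in which both hindered vinyl groups homodimerise slowly, high dilution favours cyclisation, and the Z-cyclodecene (about 3 kcal/mol below E) is the product of reversible metathesis, with no stereocentre touched.

Step 7
Reactants: 11 (1R,2Z,4R,7S)-4-(2-hydroxypropan-2-yl)-1,7-dimethylcyclodec-2-en-1-ol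
Product: 12 (1S,2R,6S,9R,10S)-9-(2-hydroxypropan-2-yl)-2,6-dimethyl-11-oxabicyclo[8.1.0]undecan-2-ol
Conditions: VO(acac)2 (5 mol%), t-BuOOH (1.5 equiv), CH2Cl2, 0 °C → rt
Reagents that add atoms: tert-butyl hydroperoxide CC(C)(C)OO
Why: Hydroxyl-directed vanadium epoxidation in which the tertiary allylic C4 alkoxide binds vanadium and delivers oxygen to the alkene face syn to it (the cis epoxy alcohol usual for medium-ring Z-allylic alcohols, and also the exo face with H7 eclipsing the alkene), setting C5 and the transient C6 configuration.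

Step 8
Reactants: 12 (1S,2R,6S,9R,10S)-9-(2-hydroxypropan-2-yl)-2,6-dimethyl-11-oxabicyclo[8.1.0]undecan-2-ol; 13 angelic acid [(2Z)-2-methylbut-2-enoic acid]
Product: 14 (1R,2S,3R,7S,10R)-2,3-dihydroxy-10-(2-hydroxypropan-2-yl)-3,7-dimethylcyclodecyl (2Z)-2-methylbut-2-enoate (target)
Conditions: Ti(OiPr)4 (2.2 equiv), 13 (3 equiv), CH2Cl2, 0 °C → rt; aq. tartaric acid work-up
Reagents that add atoms: none
Why: Proposed new method: a double-alkoxide titanium template in which the syn C4 alkoxide holds one tetravalent titanium centre that chelates and polarises the epoxide oxygen while the anti-disposed C11 alkoxide carries a titanium angelate on the opposite face, so the carboxylate is delivered to C6 (C5 is neopentyl) by SN2 with inversion, forming the ester C–O bond, setting C6, retaining O5 as the free hydroxyl and keeping the Z ester geometry because no base or nucleophilic catalyst is present; the closest known reaction type is the Ti(OiPr)4-mediated C3-selective opening of 2,3-epoxy alcohols by carboxylic acids, which has not been shown for tertiary carbinols, medium-ring cis-epoxides, two-alkoxide delivery or angelic acid.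

## Compound list

1 | 2-methylprop-2-en-1-ol | CC(=C)CO | starting material
2 | (S)-2-methylglycidol, [(2S)-2-methyloxiran-2-yl]methanol | OC[C@@]1(C)CO1 | intermediate (not isolated)
3 | [(2R)-2-methyloxiran-2-yl]methyl 4-methylbenzenesulfonate | Cc1ccc(cc1)S(=O)(=O)OC[C@@]1(C)CO1 | intermediate
4 | (R)-citronellyl bromide, (6R)-8-bromo-2,6-dimethyloct-2-ene | CC(C)=CCC[C@@H](C)CCBr | starting material
5 | (R)-citronellylmagnesium bromide | CC(C)=CCC[C@@H](C)CC[Mg]Br | intermediate (not isolated)
6 | (2R,6S)-2-hydroxy-2,6,10-trimethylundec-9-en-1-yl 4-methylbenzenesulfonate | Cc1ccc(cc1)S(=O)(=O)OC[C@](C)(O)CCC[C@H](C)CCC=C(C)C | intermediate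
7 | (2R)-2-[(4S)-4,8-dimethylnon-7-en-1-yl]-2-methyloxirane | C[C@@]1(CCC[C@H](C)CCC=C(C)C)CO1 | intermediate (not isolated)
8 | (3R,7S)-3,7,11-trimethyldodeca-1,10-dien-3-ol | C=C[C@](C)(O)CCC[C@H](C)CCC=C(C)C | intermediate
9 | (3R,7S)-9-[(2R)-3,3-dimethyloxiran-2-yl]-3,7-dimethylnon-1-en-3-ol | C=C[C@](C)(O)CCC[C@H](C)CC[C@H]1OC1(C)C | intermediate
10 | (3R,6S,10R)-3-ethenyl-2,6,10-trimethyldodec-11-ene-2,10-diol | C=C[C@](C)(O)CCC[C@H](C)CC[C@H](C=C)C(C)(C)O | intermediate
11 | (1R,2Z,4R,7S)-4-(2-hydroxypropan-2-yl)-1,7-dimethylcyclodec-2-en-1-ol | CC(C)(O)[C@H]1/C=C\[C@](C)(O)CCC[C@H](C)CC1 | intermediate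
12 | (1S,2R,6S,9R,10S)-9-(2-hydroxypropan-2-yl)-2,6-dimethyl-11-oxabicyclo[8.1.0]undecan-2-ol | O1[C@H]2[C@H](C(C)(C)O)CC[C@@H](C)CCC[C@@](C)(O)[C@H]21 | intermediate
13 | angelic acid, (2Z)-2-methylbut-2-enoic acid | C/C=C(/C)C(=O)O | starting material
14 | (1R,2S,3R,7S,10R)-2,3-dihydroxy-10-(2-hydroxypropan-2-yl)-3,7-dimethylcyclodecyl (2Z)-2-methylbut-2-enoate | C/C=C(/C)C(=O)O[C@@H]1[C@H](C(C)(C)O)CC[C@@H](C)CCC[C@@](C)(O)[C@H]1O | target

## Step count and risks

Total step count: 8. Longest linear sequence: 8 steps (1 → 14).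

Steps most likely to fail:

- **Step 8 (proposed new method).** Backside attack at C6 of a medium-ring epoxide may be slow, and transannular hydride shift or O6→O5 acyl migration could compete. The fallback uses known chemistry, sets out from 11 and comes back at 14. Alkene 11 is dihydroxylated syn to the C4 hydroxyl with OsO4/TMEDA (hydrogen-bond-directed, CH2Cl2, −78 °C, then aq. Na2SO3) to give the all-cis tetraol F1. SOCl2/Et3N converts its cis-5,6-diol into the cyclic sulfite F2, which RuCl3/NaIO4 oxidises to the cyclic sulfate F3. Cesium angelate F4 (from 13 and Cs2CO3, DMF, 50 °C) opens F3 at C6 with inversion (C5 is neopentyl) to give the sulfate monoester salt F5. Brief H2SO4/H2O/THF hydrolysis then gives 14.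

- **Step 6 (ring-closing metathesis).** Closing a ten-membered carbocycle from two hindered vinyl groups may give oligomers or stall. The fallback sets out from 10 and comes back at 11 and uses a temporary silicon tether. Me2Si(OTf)2/2,6-lutidine at high dilution ties the two tertiary hydroxyls together as the silylene-tethered diene F6. Metathesis with the same ruthenium catalyst then closes an eight-membered silaketal ring that can only hold a Z alkene, giving the bicyclic silaketal F7. HF·pyridine removes the tether to give 11.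

- **Step 5 (vinyl-copper opening).** SN2 at a secondary epoxide carbon next to a quaternary carbon may be slow, or may give bromohydrin or rearranged ketone. The fallback sets out from 9 and comes back at 10. Lithium acetylide–ethylenediamine complex in DMSO (a slim sp nucleophile, no Lewis acid) opens the epoxide at C7 with inversion to give the alkyne diol F8. Lindlar semi-hydrogenation (H2, Pd/CaCO3 poisoned with Pb(OAc)2, quinoline) then gives 10.

Further compounds

F1 | step 8 | (1S,2S,3R,7S,10R)-10-(2-hydroxypropan-2-yl)-3,7-dimethylcyclodecane-1,2,3-triol | O[C@H]1[C@H](C(C)(C)O)CC[C@@H](C)CCC[C@@](C)(O)[C@H]1O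
F2 | step 8 | 5,6-cyclic sulfite of F1 | O=S1O[C@H]2[C@H](C(C)(C)O)CC[C@@H](C)CCC[C@@](C)(O)[C@H]2O1
F3 | step 8 | 5,6-cyclic sulfate of F1 | O=S1(=O)O[C@H]2[C@H](C(C)(C)O)CC[C@@H](C)CCC[C@@](C)(O)[C@H]2O1
F4 | step 8 | cesium (2Z)-2-methylbut-2-enoate | C/C=C(/C)C(=O)[O-].[Cs+]
F5 | step 8 | cesium salt of the 5-O-sulfate of 14 | C/C=C(/C)C(=O)O[C@@H]1[C@H](C(C)(C)O)CC[C@@H](C)CCC[C@@](C)(O)[C@H]1OS(=O)(=O)[O-].[Cs+]
F6 | step 6 | twelve-membered dimethylsilylene diether of 10 | C=C[C@@]1(C)CCC[C@H](C)CC[C@H](C=C)C(C)(C)O[Si](C)(C)O1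
F7 | step 6 | bicyclic dimethylsilylene diether of 11 | C[C@H]1CCC[C@]2(C)/C=C\[C@@H](CC1)C(C)(C)O[Si](C)(C)O2
F8 | step 5 | (3R,6S,10R)-3-ethynyl-2,6,10-trimethyldodec-11-ene-2,10-diol | C=C[C@](C)(O)CCC[C@H](C)CC[C@H](C#C)C(C)(C)O
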